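**Two drains.** Picture the starting material, S, leaving each flask by two drains: the catalyst turns it into product, and the protic impurity, H, turns it into quenched substrate.

| setting | midnight | winter | north-east | north | south-east | north-west |
|---|---|---|---|---|---|---|
| starting material | 0.33 M | 0.33 M | 0.080 M | 0.33 M | 0.33 M | 0.080 M |
| protic impurity | 0.066 M | 0.066 M | 0.0150 M | 0.0150 M | 0.0660 M | 0.0660 M |
| free catalyst | 0.26 mM | 0.34 mM | 0.17 mM | 0.17 mM | 0.17 mM | 0.17 mM |
| temperature | 25 °C | 25 °C | 25 °C | 25 °C | 25 °C | 25 °C |
| remark | run made earlier | run made earlier |  |  |  |  |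
| time |  |  | 1.0 h | 1.0 h | 1.0 h | 1.0 h |

- midnight (time / min: product / %, starting material / %): 5.00: 9.1, 75.2; 10.0: 16.8, 64.6; 15.0: 23.9, 56.5; 20.0: 30.3, 50.2
- winter (time / min: product / %, starting material / %): 5.00: 12.2, 73.2; 10.0: 22.8, 60.2; 15.0: 29.8, 50.3; 20.0: 36.5, 43.4

(scatter of a reading: 0.5 percentage points)

1. the flasks by amount of product, in percent of the starting material charged, highest first, at 1.0 h (north-east / north / south-east / north-west)
2. the amount of product, in percent of the starting material charged of the flask you put first, at 1.0 h
3. the amount of product, in percent of the starting material charged of the flask you put last, at 1.0 h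

**Break-even level.** Each drain has a time constant. Through the catalyst, at concentration c, it is the reciprocal of k_c·c; through the impurity, it is the reciprocal of k_q·H. Both rates are proportional to S, so S cancels from their ratio. We call H* = k_c·c/k_q the break-even level, the impurity level at which the two time constants are equal. Dividing one rate by the other gives a rule, for steady c and k_c: product made equals H* times ln(charge of H / H left).

**Reading H\*.** In the midnight run, starting material plus product is short by 19.5 % at 20.0 min, close to the impurity charge of 20.0 %, so we count one impurity used per starting material lost. The shortfall at 5.00 min and the product then give H* = 0.0195 M; the winter run gives 0.0307 M. Scaling each to 0.17 mM of catalyst and averaging, as readings, gives H* = 0.0141 M.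

**Our reckoning.** North-west starts at 4.69 times H*, so the quench leads there. Suppose its starting material runs to the finish with 0.0110 M of impurity left. The quench then took 0.0550 M and the rule gives 0.0253 M of product, together 0.0802 M, which matches the charge of 0.080 M. That is 31.6 % product at the finish.

**The forecast.** It orders the flasks north > north-east > south-east > north-west, with 54 % on top (range 47 % to 60 %) and 30 % last (range 24 % to 35 %), and notes: “Any deactivation would hurt the high-S flasks more”.

**The flasks.** The order is north-east > north > south-east > north-west: north-east leads with 56.3 %, and north-west stays last at 31.7 %, inside the forecast's range.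

    starting material + free catalyst ⇌ catalyst intermediate A (K = 68.0 L mol⁻¹, k = 2.00 L mol⁻¹ s⁻¹, Ea = 51.0 kJ mol⁻¹, ΔH = −12.0 kJ mol⁻¹)
    catalyst intermediate A ⇌ catalyst intermediate B (K = 4.30, k = 2.70 s⁻¹, Ea = 73.0 kJ mol⁻¹, ΔH = −45.0 kJ mol⁻¹)
    catalyst intermediate B → free catalyst + product (k = 4.30 s⁻¹, Ea = 65.0 kJ mol⁻¹)
    catalyst intermediate A → spent catalyst (k = 8.90 × 10⁻⁴ s⁻¹, Ea = 95.0 kJ mol⁻¹)
    starting material + protic impurity → quenched substrate (k = 0.0170 L mol⁻¹ s⁻¹, Ea = 54.0 kJ mol⁻¹)
    (constants at 25 °C)

Without the quench, north-west makes 65.3 %. With 25 % of its impurity left after 1.00 h, our H* gives 24.4 %, so north-west runs 1.30 times higher than the rule. A neighbour, north-west with 4.3 × 10⁻⁵ M of catalyst, left 15 % of its impurity. H* scaled to that catalyst gives 8.50 %, and the same factor makes it 11.1 %; that flask made 10.9 %.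

All runs are calculated with made-up constants; scatter was added.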